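Readings and results stem from a simulated flask on assumed constants, noise included.

| flask | starting material | partner | free catalyst | remark | time |
|---|---|---|---|---|---|
| east | 0.050 M | 0.060 M | 0.14 mM | run made earlier |  |
| south-east | 0.050 M | 0.060 M | 0.61 mM | run made earlier |  |
| north-east | 0.050 M | 0.081 M | 0.50 mM | run made earlier |  |
| Wednesday's | 0.050 M | 0.0600 M | 0.50 mM |  | 8.0 h |
| Friday's | 0.050 M | 0.100 M | 0.12 mM |  | 8.0 h |

| run | time / h | target / % | starting material / % |
|---|---|---|---|
| east | 0.417 | 0 | 100.8 |
| east | 1.33 | 4.8 | 96.8 |
| east | 2.50 | 5.4 | 94.7 |
| east | 3.00 | 7.1 | 93.7 |
| east | 5.00 | 9.0 | 92.4 |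
| east | 6.00 | 9.7 | 90.5 |
| east | 8.00 | 13.1 | 89.8 |
| south-east | 0.417 | 4.5 | 94.4 |
| south-east | 1.33 | 12.4 | 87.4 |
| south-east | 2.50 | 19.9 | 81.6 |
| south-east | 3.00 | 20.1 | 79.2 |
| south-east | 5.00 | 23.4 | 75.4 |
| south-east | 6.00 | 24.8 | 75.8 |
| south-east | 8.00 | 25.0 | 74.5 |
| north-east | 0.667 | 7.0 | 93.1 |
| north-east | 1.33 | 13.8 | 84.6 |
| north-east | 2.50 | 21.9 | 79.1 |
| north-east | 4.00 | 23.7 | 74.0 |
| north-east | 8.00 | 27.8 | 71.6 |

(readings scatter by 1 percentage point)

- a species is counted by the starting material in it: one side product counts as two
- amounts and yields of target count idle complex too
- steps under discussion: free catalyst + target <-> idle complex; partner + free catalyst -> catalyst intermediate A; starting material + catalyst intermediate A -> catalyst intermediate B; partner -> decomposed reagent; starting material + target -> side product; catalyst intermediate B -> free catalyst + target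

1. the flask that ends with the higher amount of target, in percent of the starting material charged, or "neither" when 2 percentage points or less lies between them (Wednesday's / Friday's / neither)
2. final target, as a percentage of the starting material charged, in Wednesday's
3. final target, as a percentage of the starting material charged, in Friday's

**Fraction left.** If the catalyst had simply kept turning at a steady pace, a pseudo-first-order picture, the log of the fraction of starting material left would have grown with the loading. By loading I mean free catalyst as a fraction of the starting material charged. From east to south-east at 8.0 h, the loading grew by a factor of 4.36, but the log grew by 2.74. Inside the south-east run, time grew by 6.02 and the log by 2.19. So I dropped that picture.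

**Square number.** I supposed instead that the pace fell as target appeared, as it would with catalyst held in idle complex (product inhibition). Then, at a fixed time, the fraction gone, squared, should go with loading times equivalents of partner, meaning partner charged over starting material charged. South-east gave 4.44 and north-east 4.98. I carried their mean, 4.71, as the square number: fraction gone at 8.0 h, squared, over loading times equivalents.

**East objects.** East gave 3.10, which is lower than my mean. But its fraction gone was small, so 1 percentage point of scatter counted heavily. Its target reading, put through the same sum, gave 5.11, which is higher. So I kept the mean.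

**Two flasks.** The number gave 23.8% for Wednesday's and 15.0% for Friday's. But Friday's lay outside the runs, with more partner than north-east and less catalyst than east. Giving partner no effect and scaling south-east by loading, I got 11.3% for Friday's. Wednesday's stayed ahead by more than 2 points either way.

**The forecast.** It said Wednesday's, with 23.3% against 15%: “That is close to a square-root dependence, which points to strong inhibition by target through idle complex.” My Wednesday's figure stood above its figure.

**The flask.** Wednesday's ended at 22.4% and Friday's at 13.4%, so Wednesday's gave more, by 9 points.

    free catalyst + target ⇌ idle complex (K = 1300 /M, k = 1.40 /M/min)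
    partner + free catalyst → catalyst intermediate A (k = 2.90 /M/min)
    starting material + catalyst intermediate A → catalyst intermediate B (k = 70.0 /M/min)
    partner → decomposed reagent (k = 4.50 × 10⁻⁴ /min)
    starting material + target → side product (k = 0.00130 /M/min)
    catalyst intermediate B → free catalyst + target (k = 2.90 /min)

**Number again.** From the fractions gone, the square number read 4.49 in Wednesday's and 4.02 in Friday's. For the flask like Friday's but with 4.8 × 10⁻⁴ M of free catalyst, 4.71 gave 30.1%, and that flask ended at 29.3%. In Friday's, target rose from 10.2% at 4.00 h to 13.4% at 8.00 h, while idle complex climbed from 52.4% to 82.8% of the catalyst. Partner in Friday's ran down to 74.7% of its charge, its half-life by decomposition being shorter than by entering the round, 26 h against 75 h at 3.71 h.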